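The chemist who calls G a trap for J argues first, against a colleague who calls G a bystander. The flask holds E and G, and J is asked for up to 15 min.

| flask | E | G | remark | time |
|---|---|---|---|---|
| red | 33 mM | 4.6 mM | run made earlier |  |
| amber | 33 mM | 7.3 mM | run made earlier |  |
| violet | 16 mM | 3.3 mM | run made earlier |  |
| flask | 33 mM | 3.30 mM |  | 15 min |

- red (time / min: J / %, X / %): 1.33: 4.2, 0.9; 4.00: 11.7, 0; 8.00: 21.6, 0.1; 10.0: 25.1, 0.4; 15.0: 32.6, 0.3
- amber (time / min: J / %, X / %): 3.00: 9.2, 0; 6.00: 16.3, 0.4; 10.0: 23.9, 0; 12.0: 27.2, 0.2; 15.0: 31.9, 0.4
- violet (time / min: J / %, X / %): 1.33: 4.0, 0; 4.00: 12.3, 0; 8.00: 21.4, 0; 10.0: 24.8, 0; 15.0: 32.6, 0.6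

(each reading ± 0.3 percentage points)

- amount of J in percent of the E charged, at 1.5 min, 5.0 min, 10 min and 15 min

They agree on the start. The readings at 4.00 min in red and violet, averaged, give E a first-order constant of 0.0320 min⁻¹. So 38.1% of the E should have turned into J by 15 min, yet red shows 32.6%, a shortfall of 5.5 percentage points.

The trapper lays that shortfall on G, since amber, with the most G, stands at 31.9%. Scaled down to the flask's G, it leaves J at 34.1%.

The bystander answers that violet already had the flask's G, with about half the E, and stands at 32.6%, no higher than red. J leaks whatever G does, so she measures the leak by the drain time, the J on hand divided by the rate at which J leaves, which is the inverse of a pseudo-first-order constant.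

Between 10.0 min and 15.0 min, red and violet hold 28.8% of J on average. E makes 0.0214 min⁻¹ of the charge, while J gains 0.0153 min⁻¹. The difference is what leaves, so the drain time is 46.9 min.

Amber, with twice violet's G, tests it. From 12.0 min to 15.0 min the drain time predicts a gain of 4.3 points, and amber's readings show 4.7 points, each single reading having a scatter of 0.3 points.

My own reckoning for the flask with this drain time gives 32.2% at 15 min, a little under the forecast's last figure. The forecast takes the bystander's side with 4.7%, 14.6%, 25% and 32.5%: “So formation looks first order in E and roughly zero order in G.”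

The flask gives 4.75%, 14.4%, 25.1% and 32.8%, within the forecast's tolerance and 1.3 points below the trapper's figure.

    L → X (k = 0.0220 min⁻¹)
    X ⇌ D (K = 1.50, k = 0.110 min⁻¹)
    E → J (k = 0.0330 min⁻¹)
    X → Z (k = 0.0660 min⁻¹)
    J + G → Q (k = 1.30 M⁻¹ min⁻¹)
    J → L (k = 0.0180 min⁻¹)

With the flask's 61.0% of E and 32.8% of J at 15.0 min, the drain time makes J 2.79 times faster than it is used, and the flask itself, each step taken net, stands at 2.82. At 6.58 min, J passes into L 4.3 times as fast as it passes with G into Q. The trapper's view comes into its own on the long course of G, of whose charge the flask keeps 15.1% at 150 min.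

All runs come from a simulation from invented constants; the scatter is artificial.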